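## Analysis of the target

Entonaemin A is a 5,6,7,8-tetrahydro-1H-isochromen-8-one: a 2H-pyran (ring B: C1H2, O2, C3, C4, C4a, C8a) is fused through the tetrasubstituted C4a=C8a bond to a cyclohexenone (ring A: C4a, C5H2, C6, C7, C8, C8a), so that O2–C3=C4–C4a=C8a–C8=O forms one push–pull dienone, and C3 carries an (E)-3-hydroxyprop-1-enyl chain. Ring A holds the only two stereocentres, side by side: C6 (R, secondary, acylated) and C7 (R, tertiary carbinol with the methyl group); their oxygens are cis and the methyl group is trans to the acyloxy group. O–C6 is esterified by 2,4-dihydroxy-6-methylbenzoic acid (C1' carries the carboxyl, C2' and C4' the hydroxyls, C6' the methyl). The sensitive groups are the dienyl enol ether of ring B (acid, reversible electrocyclic opening), the C7/C8 α-ketol next to the ester (base: acyl migration from O6 to O7, acyloin-type shifts), the allylic alcohol and the free phenols. The synthesis is hard because an ester must be made between a 2,6-disubstituted benzoic acid and a secondary hydroxyl flanked by a fully substituted carbon, on a core that tolerates neither strong base nor strong acid. The strategy rests on the benzene ring of that ester: C1' and C6' are adjacent and can be the two sp carbons of a but-2-ynoate on O–C6, while C2'–C3'–C4'–C5', oxygenated at C2' and C4', corresponds to a 1,3-dioxygenated buta-1,3-diene.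

## Retrosynthetic reasoning

**27 to 26.** The last operation only removes silicon: the trimethylsilyl group on O–C7 and the tert-butyldiphenylsilyl group on the side-chain oxygen. Buffered fluoride is chosen because the α-ketol, the hindered aryl ester and the enol ether all tolerate it.

**26 to 20 and 23.** The aryl bonds C1'–C2' and C5'–C6' are cut. They flank the carboxyl-bearing and the methyl-bearing carbons, so cutting them turns the acyl group on O–C6 into a linear but-2-ynoate with no ortho substituents. This is the one place where the cut removes the steric problem of the ester instead of moving it. The forward reaction has to join the nucleophilic CH2 terminus of diene 23 to the methyl-bearing alkyne carbon of 20, close the ring at the ester-bearing carbon, and aromatise by loss of the methoxy group, all without touching the dienone.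

**20 to 19 to 17 and 18.** The O7–Si bond and the O6–acyl bond are cut. Core diol 17 offers a secondary and a tertiary hydroxyl, so acid 18 is expected to go onto O–C6 alone. The tertiary hydroxyl is then capped so that it cannot protonate the ketene-acetal diene in the key step.

**17 to 15 (through 16).** The C4a–C8a bond and the O2–C1 bond are cut, which opens both rings at once to the acyclic dihydroxy enone–ynone 15. Forward, an amine catalyst triggers a Michael ring closure of the vinyl ketone onto the ynone, and the resulting 1-oxatriene 16 closes to the pyran by oxa-6π electrocyclisation. This cut is preferred to building ring B onto a preformed ring A for three reasons: the tetrasubstituted alkene and the pyran regiochemistry (O2 on C3, CH2 on C8a) are then fixed by connectivity, no cross-coupling is needed, and C6 and C7 sit on an open chain that a chiral-pool lactone can supply.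

**15 to 14 to 13 to 12 and 3.** The isopropylidene group is put back on the diol. Both ketones are traced to carbinols, so the vinyl ketone and the ynone appear together in one oxidation and are not carried through organometallic steps. The C3–C4 bond is cut between the terminal alkyne of 12 and the aldehyde carbon of enal 3, a plain acetylide addition.

**12 to 11 to 10.** The alkyne C–Si bond and the C8–C8a bond are cut. Aldehyde 10 has no α-hydrogen, so adding a vinyl Grignard reagent cannot disturb C7.

**10 to 9 to 7 (through 8).** The C8 aldehyde is traced to a vinyl group and the C5–C4a bond to displacement of primary triflate 8 by an alkynyllithium. The vinyl mask is deliberate: any carbonyl-type or hydroxyl oxygen on C8 would close onto an activated C5 in a five-membered ring (lactone 5 is exactly that ring), whereas an alkene cannot.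

**7 to 6 to 5 to 4.** Methylenation of lactol 6, partial reduction of lactone 5 and ketalisation lead back to lactone 4. Its C3 and C4 are C7 and C6 of the target with the correct absolute configuration, (3R,4R) corresponding to (7R,6R), and with the cis relationship built in. Both stereocentres are therefore bought, not made.

**Side pieces.** Enal 3 comes from diol 1 through mono-ether 2. Diene 23 comes from keto ester 21 through enol ether 22. The side-chain oxygen is carried as a tert-butyldiphenylsilyl ether because it must pass one aqueous acid step.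

## Alternatives that were turned down

**Alternative 1:** The C3=C4 bond of ring B is cut. Forward, the phosphonium salt A1 (ring A as the diol acetonide, C4 as CH2–PPh3+, O2 acylated by an (E)-4-silyloxybut-2-enoyl group) is deprotonated, and the C4 ylide olefinates the ester carbonyl to give the bicyclic acetonide A2.
- For it: the enol ether can only form in the six-membered mode, so the ring-B regiochemistry is at least as secure as in the cascade used here, and the diol stays protected.
- Against it: the ylide is vinylogously stabilised by the C8 ketone through C4a=C8a, so it is a weak nucleophile. Its partner is an ester that is also an enoate, so conjugate addition and γ-deprotonation compete with carbonyl olefination. A1 needs a ring A with a differentiated CH2O and CH2Br on a tetrasubstituted enone, which costs more steps than the chain leading to 15, and the halide is prone to elimination toward an arene.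
- Comparison: A2 still lacks the aryl ester, so the hardest bond of the target is left open. The chosen strategy spends its key step on exactly that bond.

**Alternative 2:** The C7–C8 bond is cut. Forward, a chiral triazolium-derived carbene turns the C8a aldehyde of the 2H-pyran keto aldehyde A3 into an acyl-anion equivalent that adds to the tethered methyl ketone, closing ring A and giving A4 with O–C6 silylated and O–C7 free.
- For it: the tertiary carbinol is created catalytically, and the two hydroxyls emerge already differentiated. On that point it is stronger than the chosen route, which relies on the secondary-versus-tertiary reactivity difference.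
- Against it: the aldehyde of A3 is the end of a β-alkoxy dienal (O2–C3=C4–C4a=C8a–CHO) and therefore a poor electrophile for the carbene. The ketone is α-silyloxylated at C6, so the base needed to generate the carbene can epimerise C6. The cis relationship depends on catalyst and substrate control pulling the same way. A3 is itself a long synthesis of a labile pyran.
- Comparison: step economy is no better, and the aryl ester is again not addressed. The chosen route takes both stereocentres from the chiral pool and has no stereochemical risk.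

**Alternative 3:** The O6–acyl bond and the C1'–C6' bond of the arene are cut. Forward, thermolysis of the diketo-dioxinone A6 in the presence of the core diol A5 acylates O–C6 by ketene capture; the resulting 3,5,7-trioxo ester closes by aldol condensation and dehydrates to the resorcylate A7.
- For it: ketene capture is one of the best acylations of hindered alcohols, it is neutral, it needs no protection of O–C7, and it reaches the aryl ester in one step from the diol where the chosen route needs three. On step count at the end of the synthesis it is stronger.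
- Against it: the intermediate is a polyketone ester whose alkoxy part is the precious core. It can cyclise through oxygen to a hydroxy-pyranone and expel the core alcohol. The C-aldol aromatisation usually needs base or acid, which the α-ketol and the vinylogous ester do not like. The cis tertiary hydroxyl sits next to a β-keto ester and can take the acyl group over. A6 itself costs two to three steps.
- Comparison: the chosen strategy pays two extra steps and receives an aromatisation that runs by elimination under neutral thermal conditions, with the regiochemistry fixed by the cycloaddition and no intermediate from which the alcohol can be lost.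

Key step: step 18

Remark on the chemistry: lactone 4 is taken as a purchasable chiral-pool compound (the natural D-erythro saccharinic lactone).

## Route

Step 1
Reactants: 1 (Z)-but-2-ene-1,4-diol
Product: 2 (Z)-4-[(tert-butyldiphenylsilyl)oxy]but-2-en-1-ol
Conditions: NaH (1.0 equiv), THF, 0 °C to rt; then t-BuPh2SiCl (1.0 equiv)
Reagents that add atoms: tert-butyl(chloro)diphenylsilane, CC(C)(C)[Si](Cl)(c1ccccc1)c1ccccc1
Why: O-silylation of the sparingly soluble monosodium alkoxide of a symmetrical diol (statistical monoprotection) should stop at the mono-ether.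

Step 2
Reactants: 2 (Z)-4-[(tert-butyldiphenylsilyl)oxy]but-2-en-1-ol
Product: 3 (E)-4-[(tert-butyldiphenylsilyl)oxy]but-2-enal
Conditions: [C5H5NH][CrO3Cl], CH2Cl2, rt
Reagents that add atoms: none
Why: Oxidation of the allylic alcohol by hexavalent chromium (Corey–Suggs oxidation); the mildly acidic medium should equilibrate the first-formed (Z)-enal to the more stable (E)-enal.

Step 3
Reactants: 4 2-C-methyl-D-erythrono-1,4-lactone [(3R,4R)-3,4-dihydroxy-3-methyloxolan-2-one]
Product: 5 2,3-O-isopropylidene-2-C-methyl-D-erythrono-1,4-lactone [(3aR,6aR)-2,2,3a-trimethyldihydrofuro[3,4-d][1,3]dioxol-4(3aH)-one]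
Conditions: Me2C(OMe)2, TsOH (cat.), acetone, rt
Reagents that add atoms: 2,2-dimethoxypropane, COC(C)(C)OC
Why: Acid-catalysed transketalisation; the cis-diol of the γ-lactone closes a cis-fused dioxolane and neither stereocentre is touched.

Step 4
Reactants: 5 2,3-O-isopropylidene-2-C-methyl-D-erythrono-1,4-lactone
Product: 6 2,3-O-isopropylidene-2-C-methyl-D-erythrofuranose [(3aR,6aR)-2,2,3a-trimethyltetrahydrofuro[3,4-d][1,3]dioxol-4-ol, both anomers]
Conditions: i-Bu2AlH, CH2Cl2, −78 °C
Reagents that add atoms: none
Why: Partial reduction of a γ-lactone; the tetrahedral aluminium alkoxide is stable at −78 °C and gives the lactol on work-up.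

Step 5
Reactants: 6 2,3-O-isopropylidene-2-C-methyl-D-erythrofuranose
Product: 7 [(4R,5S)-5-ethenyl-2,2,5-trimethyl-1,3-dioxolan-4-yl]methanol
Conditions: Ph3PCH3Br, KOt-Bu (excess), THF, 0 °C to reflux
Reagents that add atoms: methyltriphenylphosphonium bromide, C[P+](c1ccccc1)(c1ccccc1)c1ccccc1.[Br-]
Why: Wittig methylenation of the open hydroxy-aldehyde tautomer of the lactol; the aldehyde carbon is attached to a fully substituted carbon, so no epimerisation is possible.

Step 6
Reactants: 7 [(4R,5S)-5-ethenyl-2,2,5-trimethyl-1,3-dioxolan-4-yl]methanol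
Product: 9 trimethyl{3-[(4R,5S)-5-ethenyl-2,2,5-trimethyl-1,3-dioxolan-4-yl]prop-1-yn-1-yl}silane, via primary triflate 8 (not isolated)
Conditions: Tf2O, 2,6-lutidine, CH2Cl2, −78 °C; then Me3SiC≡CLi (from Me3SiC≡CH, n-BuLi), THF/DMPU, −78 to −20 °C
Reagents that add atoms: ethynyltrimethylsilane, C#C[Si](C)(C)C
Why: SN2 displacement of a primary triflate by a lithium acetylide forms the C5–C4a bond; C8 is present as a vinyl group and cannot act as a neighbouring nucleophile, and C6 is not a reacting centre.

Step 7
Reactants: 9 trimethyl{3-[(4R,5S)-5-ethenyl-2,2,5-trimethyl-1,3-dioxolan-4-yl]prop-1-yn-1-yl}silane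
Product: 10 (4R,5R)-2,2,4-trimethyl-5-[3-(trimethylsilyl)prop-2-yn-1-yl]-1,3-dioxolane-4-carbaldehyde
Conditions: O3, CH2Cl2, −78 °C (dye end-point); then PPh3
Reagents that add atoms: ozone, [O-][O+]=O
Why: Ozonolysis of the monosubstituted alkene, which reacts far faster than the silylated alkyne; reductive work-up gives a non-enolisable aldehyde.

Step 8
Reactants: 10 (4R,5R)-2,2,4-trimethyl-5-[3-(trimethylsilyl)prop-2-yn-1-yl]-1,3-dioxolane-4-carbaldehyde
Product: 11 1-{2,2,4-trimethyl-5-[3-(trimethylsilyl)prop-2-yn-1-yl]-1,3-dioxolan-4-yl}prop-2-en-1-ol (dioxolane carbons as in 10, carbinol carbon as both epimers)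
Conditions: CH2=CHMgBr, THF, −78 to 0 °C
Reagents that add atoms: vinylmagnesium bromide, C=C[Mg]Br
Why: Grignard 1,2-addition forms the C8–C8a bond; the new carbinol centre is a mixture that the later oxidation erases.

Step 9
Reactants: 11 1-{2,2,4-trimethyl-5-[3-(trimethylsilyl)prop-2-yn-1-yl]-1,3-dioxolan-4-yl}prop-2-en-1-ol
Product: 12 1-[2,2,4-trimethyl-5-(prop-2-yn-1-yl)-1,3-dioxolan-4-yl]prop-2-en-1-ol (dioxolane carbons as in 10, carbinol carbon as both epimers)
Conditions: K2CO3 (cat.), MeOH, rt
Reagents that add atoms: none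
Why: Base-catalysed methanolysis of the alkynyl C–Si bond; the ketal and the allylic alcohol are inert.

Step 10
Reactants: 12 1-[2,2,4-trimethyl-5-(prop-2-yn-1-yl)-1,3-dioxolan-4-yl]prop-2-en-1-ol; 3 (E)-4-[(tert-butyldiphenylsilyl)oxy]but-2-enal
Product: 13 (E)-1-[(tert-butyldiphenylsilyl)oxy]-7-[5-(1-hydroxyprop-2-en-1-yl)-2,2,5-trimethyl-1,3-dioxolan-4-yl]hept-2-en-5-yn-4-ol (dioxolane carbons as in 10, both carbinol carbons as epimer mixtures)
Conditions: n-BuLi (2.1 equiv), THF, −78 to 0 °C; then 3, −78 °C
Reagents that add atoms: none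
Why: The lithium alkoxide/lithium acetylide dianion adds 1,2 to the enal (acetylide addition to an aldehyde) and forms the C3–C4 bond; both carbinol centres are oxidised in the next step.

Step 11
Reactants: 13 (E)-1-[(tert-butyldiphenylsilyl)oxy]-7-[5-(1-hydroxyprop-2-en-1-yl)-2,2,5-trimethyl-1,3-dioxolan-4-yl]hept-2-en-5-yn-4-ol
Product: 14 (E)-1-[(tert-butyldiphenylsilyl)oxy]-7-[(4R,5R)-2,2,5-trimethyl-5-(prop-2-enoyl)-1,3-dioxolan-4-yl]hept-2-en-5-yn-4-one
Conditions: Dess–Martin periodinane (3 equiv), CH2Cl2, 0 °C to rt
Reagents that add atoms: none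
Why: Dess–Martin oxidation converts the allylic and the propargylic carbinol in one operation under non-basic conditions, so the vinyl ketone and the ynone appear only now and the ketal and silyl ether survive.

Step 12
Reactants: 14 (E)-1-[(tert-butyldiphenylsilyl)oxy]-7-[(4R,5R)-2,2,5-trimethyl-5-(prop-2-enoyl)-1,3-dioxolan-4-yl]hept-2-en-5-yn-4-one
Product: 15 (4R,5R,10E)-12-[(tert-butyldiphenylsilyl)oxy]-4,5-dihydroxy-4-methyldodeca-1,10-dien-7-yne-3,9-dione
Conditions: CF3CO2H/H2O (4:1), 0 °C
Reagents that add atoms: none
Why: Acid hydrolysis of the isopropylidene ketal; neither enone has an acid-labile group and a primary tert-butyldiphenylsilyl ether should withstand cold aqueous CF3CO2H.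

Step 13
Reactants: 15 (4R,5R,10E)-12-[(tert-butyldiphenylsilyl)oxy]-4,5-dihydroxy-4-methyldodeca-1,10-dien-7-yne-3,9-dione
Product: 17 (6R,7R)-3-{(E)-3-[(tert-butyldiphenylsilyl)oxy]prop-1-en-1-yl}-6,7-dihydroxy-7-methyl-6,7-dihydro-1H-isochromen-8(5H)-one, via exocyclic 1-oxatriene 16 (not isolated)
Conditions: DABCO (0.2 equiv), CHCl3, rt
Reagents that add atoms: none
Why: Nucleophile-catalysed cycloisomerisation of an enone–ynone, a reaction type established for closely related dihydroxy enone–ynones: DABCO adds to C1 of the vinyl ketone, the ammonium enolate closes ring A by 6-exo-dig Michael addition of C8a to C4a (Rauhut–Currier type), proton transfer and loss of DABCO give 16, and its oxa-6π electrocyclisation closes ring B; C6 and C7 are spectators.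

Step 14
Reactants: 17 (6R,7R)-3-{(E)-3-[(tert-butyldiphenylsilyl)oxy]prop-1-en-1-yl}-6,7-dihydroxy-7-methyl-6,7-dihydro-1H-isochromen-8(5H)-one; 18 but-2-ynoic acid
Product: 19 (6R,7R)-3-{(E)-3-[(tert-butyldiphenylsilyl)oxy]prop-1-en-1-yl}-7-hydroxy-7-methyl-8-oxo-5,6,7,8-tetrahydro-1H-isochromen-6-yl but-2-ynoate
Conditions: DCC, DMAP (0.1 equiv), CH2Cl2, 0 °C
Reagents that add atoms: none
Why: Steglich esterification with a small linear acid; the secondary C6 hydroxyl should react and the tertiary C7 hydroxyl should not, and low temperature with little DMAP limits isomerisation of the activated ynoate.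

Step 15
Reactants: 19 (6R,7R)-3-{(E)-3-[(tert-butyldiphenylsilyl)oxy]prop-1-en-1-yl}-7-hydroxy-7-methyl-8-oxo-5,6,7,8-tetrahydro-1H-isochromen-6-yl but-2-ynoate
Product: 20 (6R,7R)-3-{(E)-3-[(tert-butyldiphenylsilyl)oxy]prop-1-en-1-yl}-7-methyl-8-oxo-7-[(trimethylsilyl)oxy]-5,6,7,8-tetrahydro-1H-isochromen-6-yl but-2-ynoate
Conditions: Me3SiOTf, 2,6-lutidine, CH2Cl2, −78 °C
Reagents that add atoms: trimethylsilyl trifluoromethanesulfonate, C[Si](C)(C)OS(=O)(=O)C(F)(F)F
Why: Silylation of the tertiary α-ketol hydroxyl with a silyl triflate and a hindered base removes the only proton that would quench the ketene-acetal diene.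

Step 16
Reactants: 21 methyl acetoacetate
Product: 22 methyl 3-[(trimethylsilyl)oxy]but-2-enoate (mixture of geometric isomers)
Conditions: Me3SiCl, Et3N, hexane, rt
Reagents that add atoms: chlorotrimethylsilane, C[Si](C)(C)Cl
Why: O-silylation of the enol of a β-keto ester.

Step 17
Reactants: 22 methyl 3-[(trimethylsilyl)oxy]but-2-enoate
Product: 23 (Z)-1-methoxy-1,3-bis[(trimethylsilyl)oxy]buta-1,3-diene
Conditions: LiN(i-Pr)2, THF, −78 °C; then Me3SiCl
Reagents that add atoms: chlorotrimethylsilane, C[Si](C)(C)Cl
Why: γ-Deprotonation of the vinylogous ester and O-silylation of the dienolate give the silyl ketene-acetal diene.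

Step 18
Reactants: 20 (6R,7R)-3-{(E)-3-[(tert-butyldiphenylsilyl)oxy]prop-1-en-1-yl}-7-methyl-8-oxo-7-[(trimethylsilyl)oxy]-5,6,7,8-tetrahydro-1H-isochromen-6-yl but-2-ynoate; 23 (Z)-1-methoxy-1,3-bis[(trimethylsilyl)oxy]buta-1,3-diene
Product: 26 (6R,7R)-3-{(E)-3-[(tert-butyldiphenylsilyl)oxy]prop-1-en-1-yl}-7-methyl-8-oxo-7-[(trimethylsilyl)oxy]-5,6,7,8-tetrahydro-1H-isochromen-6-yl 2,4-dihydroxy-6-methylbenzoate, via cyclohexa-1,4-diene cycloadduct 24 (not isolated), via bis(trimethylsilyl) aryl ether 25 (not isolated)
Conditions: 23 (4 equiv), toluene, 110 °C, sealed tube; then SiO2, moist EtOAc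
Reagents that add atoms: none
Why: This is a thermal [4+2] cycloaddition of an electron-rich 1,1,3-trioxygenated diene with an alkynoate, the known route from 1-alkoxy-1,3-bis(silyloxy)butadienes and acetylenic esters to resorcylates. Bond formation is strongly asynchronous: the terminal CH2 of 23 (largest HOMO coefficient) bonds to the methyl-bearing β-carbon of the ynoate (largest LUMO coefficient) and the ketene-acetal carbon then closes onto the α-carbon, which places the hydroxyl and the methyl group on the two carbons flanking the ester. The six-membered carbocycle is closed by this intermolecular cycloaddition and appears as the cyclohexa-1,4-diene 24 with a mixed methyl silyl ketal carbon; 1,4-loss of methanol from that carbon and the ring CH2 aromatises it to 25, the silyloxy group being kept as is usual for mixed silyl ketene-acetal dienes. The two aryl silyl ethers of 25 are far more labile than the tertiary alkyl silyl ether and should hydrolyse on silica to leave 26. No stereocentre is formed (the ketal carbon of 24 is transient) and C6 and C7 are untouched under neutral thermal conditions. The step needs chemoselectivity for the ynoate over the other π-systems of 20: the C3=C4–C4a=C8a unit is a push–pull vinylogous ester with a tetrasubstituted, poorly dienophilic C4a=C8a bond and is far less electron-rich than 23, the side-chain alkene is unactivated, and the C8 ketone does not react with 23 without a Lewis acid. The hydroxyl that would protonate 23 was capped in step 15, and 23 is used in excess to outpace its own thermal decay.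

Step 19
Reactants: 26 (6R,7R)-3-{(E)-3-[(tert-butyldiphenylsilyl)oxy]prop-1-en-1-yl}-7-methyl-8-oxo-7-[(trimethylsilyl)oxy]-5,6,7,8-tetrahydro-1H-isochromen-6-yl 2,4-dihydroxy-6-methylbenzoate
Product: 27 entonaemin A [(6R,7R)-7-hydroxy-3-[(E)-3-hydroxyprop-1-en-1-yl]-7-methyl-8-oxo-5,6,7,8-tetrahydro-1H-isochromen-6-yl 2,4-dihydroxy-6-methylbenzoate]
Conditions: HF·pyridine, pyridine, THF, 0 °C to rt
Reagents that add atoms: none
Why: Buffered fluoride cleaves the tertiary trimethylsilyl ether and the primary tert-butyldiphenylsilyl ether; the hindered aryl ester, the α-ketol and the pyran should be stable at this pH, and no stereocentre is involved.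

## Compound list

1 | (Z)-but-2-ene-1,4-diol | OC/C=C\CO | starting material
2 | (Z)-4-[(tert-butyldiphenylsilyl)oxy]but-2-en-1-ol | OC/C=C\CO[Si](c1ccccc1)(c1ccccc1)C(C)(C)C | intermediate
3 | (E)-4-[(tert-butyldiphenylsilyl)oxy]but-2-enal | O=C/C=C/CO[Si](c1ccccc1)(c1ccccc1)C(C)(C)C | intermediate
4 | 2-C-methyl-D-erythrono-1,4-lactone, (3R,4R)-3,4-dihydroxy-3-methyloxolan-2-one | O[C@@H]1COC(=O)[C@]1(C)O | starting material
5 | 2,3-O-isopropylidene-2-C-methyl-D-erythrono-1,4-lactone, (3aR,6aR)-2,2,3a-trimethyldihydrofuro[3,4-d][1,3]dioxol-4(3aH)-one | CC1(C)O[C@@H]2COC(=O)[C@]2(C)O1 | intermediate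
6 | 2,3-O-isopropylidene-2-C-methyl-D-erythrofuranose (lactol, both anomers) | CC1(C)O[C@@H]2COC(O)[C@]2(C)O1 | intermediate
7 | [(4R,5S)-5-ethenyl-2,2,5-trimethyl-1,3-dioxolan-4-yl]methanol | CC1(C)O[C@H](CO)[C@@](C=C)(C)O1 | intermediate
8 | [(4R,5S)-5-ethenyl-2,2,5-trimethyl-1,3-dioxolan-4-yl]methyl trifluoromethanesulfonate | CC1(C)O[C@H](COS(=O)(=O)C(F)(F)F)[C@@](C=C)(C)O1 | intermediate
9 | trimethyl{3-[(4R,5S)-5-ethenyl-2,2,5-trimethyl-1,3-dioxolan-4-yl]prop-1-yn-1-yl}silane | CC1(C)O[C@H](CC#C[Si](C)(C)C)[C@@](C=C)(C)O1 | intermediate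
10 | (4R,5R)-2,2,4-trimethyl-5-[3-(trimethylsilyl)prop-2-yn-1-yl]-1,3-dioxolane-4-carbaldehyde | CC1(C)O[C@H](CC#C[Si](C)(C)C)[C@@](C=O)(C)O1 | intermediate
11 | 1-{2,2,4-trimethyl-5-[3-(trimethylsilyl)prop-2-yn-1-yl]-1,3-dioxolan-4-yl}prop-2-en-1-ol (dioxolane carbons as in 10, carbinol epimers) | CC1(C)O[C@H](CC#C[Si](C)(C)C)[C@@](C(O)C=C)(C)O1 | intermediate
12 | 1-[2,2,4-trimethyl-5-(prop-2-yn-1-yl)-1,3-dioxolan-4-yl]prop-2-en-1-ol (dioxolane carbons as in 10, carbinol epimers) | CC1(C)O[C@H](CC#C)[C@@](C(O)C=C)(C)O1 | intermediate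
13 | (E)-1-[(tert-butyldiphenylsilyl)oxy]-7-[5-(1-hydroxyprop-2-en-1-yl)-2,2,5-trimethyl-1,3-dioxolan-4-yl]hept-2-en-5-yn-4-ol (dioxolane carbons as in 10, carbinol epimers) | CC1(C)O[C@H](CC#CC(O)/C=C/CO[Si](c2ccccc2)(c2ccccc2)C(C)(C)C)[C@@](C(O)C=C)(C)O1 | intermediate
14 | (E)-1-[(tert-butyldiphenylsilyl)oxy]-7-[(4R,5R)-2,2,5-trimethyl-5-(prop-2-enoyl)-1,3-dioxolan-4-yl]hept-2-en-5-yn-4-one | CC1(C)O[C@H](CC#CC(=O)/C=C/CO[Si](c2ccccc2)(c2ccccc2)C(C)(C)C)[C@@](C(=O)C=C)(C)O1 | intermediate
15 | (4R,5R,10E)-12-[(tert-butyldiphenylsilyl)oxy]-4,5-dihydroxy-4-methyldodeca-1,10-dien-7-yne-3,9-dione | O[C@H](CC#CC(=O)/C=C/CO[Si](c1ccccc1)(c1ccccc1)C(C)(C)C)[C@@](C(=O)C=C)(C)O | intermediate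
16 | (2R,3R,5Z)-5-{(E)-4-[(tert-butyldiphenylsilyl)oxy]-2-oxobut-3-en-1-ylidene}-2,3-dihydroxy-2-methyl-6-methylidenecyclohexan-1-one | C=C1C(=O)[C@](C)(O)[C@H](O)C/C1=C/C(=O)/C=C/CO[Si](c1ccccc1)(c1ccccc1)C(C)(C)C | intermediate
17 | (6R,7R)-3-{(E)-3-[(tert-butyldiphenylsilyl)oxy]prop-1-en-1-yl}-6,7-dihydroxy-7-methyl-6,7-dihydro-1H-isochromen-8(5H)-one | O[C@@H]1CC2=C(COC(/C=C/CO[Si](c3ccccc3)(c3ccccc3)C(C)(C)C)=C2)C(=O)[C@]1(C)O | intermediate
18 | but-2-ynoic acid | CC#CC(=O)O | starting material
19 | (6R,7R)-3-{(E)-3-[(tert-butyldiphenylsilyl)oxy]prop-1-en-1-yl}-7-hydroxy-7-methyl-8-oxo-5,6,7,8-tetrahydro-1H-isochromen-6-yl but-2-ynoate | CC#CC(=O)O[C@@H]1CC2=C(COC(/C=C/CO[Si](c3ccccc3)(c3ccccc3)C(C)(C)C)=C2)C(=O)[C@]1(C)O | intermediate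
20 | (6R,7R)-3-{(E)-3-[(tert-butyldiphenylsilyl)oxy]prop-1-en-1-yl}-7-methyl-8-oxo-7-[(trimethylsilyl)oxy]-5,6,7,8-tetrahydro-1H-isochromen-6-yl but-2-ynoate | CC#CC(=O)O[C@@H]1CC2=C(COC(/C=C/CO[Si](c3ccccc3)(c3ccccc3)C(C)(C)C)=C2)C(=O)[C@]1(C)O[Si](C)(C)C | intermediate
21 | methyl acetoacetate | COC(=O)CC(C)=O | starting material
22 | methyl 3-[(trimethylsilyl)oxy]but-2-enoate (mixture of geometric isomers) | COC(=O)C=C(C)O[Si](C)(C)C | intermediate
23 | (Z)-1-methoxy-1,3-bis[(trimethylsilyl)oxy]buta-1,3-diene | CO/C(O[Si](C)(C)C)=C/C(=C)O[Si](C)(C)C | intermediate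
24 | 6-methoxy-2-methyl-4,6-bis[(trimethylsilyl)oxy]cyclohexa-1,4-diene-1-carboxylate of the C6 oxygen of the core of 20 (ketal carbon unassigned) | COC1(O[Si](C)(C)C)C=C(O[Si](C)(C)C)CC(C)=C1C(=O)O[C@@H]1CC2=C(COC(/C=C/CO[Si](c3ccccc3)(c3ccccc3)C(C)(C)C)=C2)C(=O)[C@]1(C)O[Si](C)(C)C | intermediate
25 | 2-methyl-4,6-bis[(trimethylsilyl)oxy]benzoate of the C6 oxygen of the core of 20 | Cc1cc(O[Si](C)(C)C)cc(O[Si](C)(C)C)c1C(=O)O[C@@H]1CC2=C(COC(/C=C/CO[Si](c3ccccc3)(c3ccccc3)C(C)(C)C)=C2)C(=O)[C@]1(C)O[Si](C)(C)C | intermediate
26 | (6R,7R)-3-{(E)-3-[(tert-butyldiphenylsilyl)oxy]prop-1-en-1-yl}-7-methyl-8-oxo-7-[(trimethylsilyl)oxy]-5,6,7,8-tetrahydro-1H-isochromen-6-yl 2,4-dihydroxy-6-methylbenzoate | Cc1cc(O)cc(O)c1C(=O)O[C@@H]1CC2=C(COC(/C=C/CO[Si](c3ccccc3)(c3ccccc3)C(C)(C)C)=C2)C(=O)[C@]1(C)O[Si](C)(C)C | intermediate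
27 | entonaemin A | Cc1cc(O)cc(O)c1C(=O)O[C@@H]1CC2=C(COC(/C=C/CO)=C2)C(=O)[C@]1(C)O | target

## Step count and least certain steps

Total: 19 steps. Longest linear sequence: 15 steps (4 to 27 through steps 3–15, 18 and 19); steps 1–2 and 16–17 make the two side pieces.

**Step 18 (key step).** The most likely failure is a cycloaddition that is too slow: the β-methyl ynoate is a modest dienophile, and at the temperature it needs the diene decays, while the core can suffer electrocyclic opening of the pyran and silyl transfer. A second failure is aromatisation with loss of the silyloxy group instead of the methoxy group, which would leave a methyl ether on the arene.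
Fallback: set out from 17 and return at 27 with a preformed arene. 2,4-Dihydroxy-6-methylbenzoic acid F1 is per-silylated (t-BuMe2SiCl, imidazole, DMF) to its tris(tert-butyldimethylsilyl) derivative F2. Treating the silyl ester with (COCl)2 and catalytic DMF gives the acid chloride F3. Acylation of 17 with F3 (Et3N, DMAP, CH2Cl2, reflux) should give the protected ester F4 on the secondary oxygen, and HF·pyridine removes all three silyl groups to give 27. This is the hindered acylation that the main route avoids, so it is held in reserve.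

**Step 13 (with the acid treatment of step 12 before it).** The vinyl ketone may oligomerise or the sequence may stall after the Michael step if the free diol chain does not fold well. The acyclic bis-acceptor 14 may also suffer hydration or polymerisation during ketal hydrolysis.
Fallback: set out from 14 and return at 17 by cyclising before unmasking. DABCO in CHCl3 acts on the ketal-protected 14, in which the dioxolane holds the two reacting arms cis and masks the α-ketol, to give the tricyclic acetonide F5. Hydrolysis of F5 with aqueous CF3CO2H in THF gives 17.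

**Step 14.** Acylation of a secondary hydroxyl next to a fully substituted carbon may be slow, and during that time the activated ynoic acid can isomerise to the allenoate under DMAP or end as the N-acylurea.
Fallback: set out from 17 and return at 19 by activating the alcohol instead of the acid. Heating 17 with Bu2SnO in toluene with removal of water gives the O6,O7-dibutylstannylene acetal F6. But-2-ynoyl chloride F7 (from 18 with (COCl)2 and catalytic DMF) at 0 °C should then acylate the tin-activated secondary oxygen and give 19 after aqueous work-up.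

## Further compounds

F1 | step 18 | 2,4-dihydroxy-6-methylbenzoic acid (orsellinic acid) | Cc1cc(O)cc(O)c1C(=O)O
F2 | step 18 | tert-butyldimethylsilyl 2,4-bis[(tert-butyldimethylsilyl)oxy]-6-methylbenzoate | Cc1cc(O[Si](C)(C)C(C)(C)C)cc(O[Si](C)(C)C(C)(C)C)c1C(=O)O[Si](C)(C)C(C)(C)C
F3 | step 18 | 2,4-bis[(tert-butyldimethylsilyl)oxy]-6-methylbenzoyl chloride | Cc1cc(O[Si](C)(C)C(C)(C)C)cc(O[Si](C)(C)C(C)(C)C)c1C(Cl)=O
F4 | step 18 | (6R,7R)-3-{(E)-3-[(tert-butyldiphenylsilyl)oxy]prop-1-en-1-yl}-7-hydroxy-7-methyl-8-oxo-5,6,7,8-tetrahydro-1H-isochromen-6-yl 2,4-bis[(tert-butyldimethylsilyl)oxy]-6-methylbenzoate | Cc1cc(O[Si](C)(C)C(C)(C)C)cc(O[Si](C)(C)C(C)(C)C)c1C(=O)O[C@@H]1CC2=C(COC(/C=C/CO[Si](c3ccccc3)(c3ccccc3)C(C)(C)C)=C2)C(=O)[C@]1(C)O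
F5 | step 13 | 6,7-O-isopropylidene derivative of 17 (cis-fused acetonide of the bicyclic core) | CC1(C)O[C@@H]2CC3=C(COC(/C=C/CO[Si](c4ccccc4)(c4ccccc4)C(C)(C)C)=C3)C(=O)[C@]2(C)O1
F6 | step 14 | O6,O7-dibutylstannylene acetal of 17 | CCCC[Sn]1(CCCC)O[C@@H]2CC3=C(COC(/C=C/CO[Si](c4ccccc4)(c4ccccc4)C(C)(C)C)=C3)C(=O)[C@]2(C)O1
F7 | step 14 | but-2-ynoyl chloride | CC#CC(Cl)=O
A1 | alternative 1 | triphenylphosphonium bromide of the ring-A acetonide enone bearing CH2–PPh3+ on C4a and the (E)-4-[(tert-butyldimethylsilyl)oxy]but-2-enoate of the C8a hydroxymethyl group | CC1(C)O[C@@H]2CC(C[P+](c3ccccc3)(c3ccccc3)c3ccccc3)=C(COC(=O)/C=C/CO[Si](C)(C)C(C)(C)C)C(=O)[C@]2(C)O1.[Br-]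
A2 | alternative 1 | bicyclic core as the 6,7-acetonide with the side chain as tert-butyldimethylsilyl ether | CC1(C)O[C@@H]2CC3=C(COC(/C=C/CO[Si](C)(C)C(C)(C)C)=C3)C(=O)[C@]2(C)O1
A3 | alternative 2 | 6-{(E)-3-[(tert-butyldimethylsilyl)oxy]prop-1-en-1-yl}-4-[(2R)-3-oxo-2-[(triethylsilyl)oxy]butyl]-2H-pyran-3-carbaldehyde | O=CC1=C(C[C@@H](O[Si](CC)(CC)CC)C(C)=O)C=C(/C=C/CO[Si](C)(C)C(C)(C)C)OC1
A4 | alternative 2 | bicyclic core with the C6 oxygen as triethylsilyl ether, the C7 hydroxyl free and the side chain as tert-butyldimethylsilyl ether | CC[Si](CC)(CC)O[C@@H]1CC2=C(COC(/C=C/CO[Si](C)(C)C(C)(C)C)=C2)C(=O)[C@]1(C)O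
A5 | alternative 3 | core diol with the side chain as tert-butyldimethylsilyl ether | O[C@@H]1CC2=C(COC(/C=C/CO[Si](C)(C)C(C)(C)C)=C2)C(=O)[C@]1(C)O
A6 | alternative 3 | 6-(2,4-dioxopentyl)-2,2-dimethyl-4H-1,3-dioxin-4-one | CC(=O)CC(=O)CC1=CC(=O)OC(C)(C)O1
A7 | alternative 3 | entonaemin A tert-butyldimethylsilyl ether (side chain) | Cc1cc(O)cc(O)c1C(=O)O[C@@H]1CC2=C(COC(/C=C/CO[Si](C)(C)C(C)(C)C)=C2)C(=O)[C@]1(C)O
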